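**Assumption:** the target is read as robinetinidol-(4β→8)-epigallocatechin 3-O-gallate, with the upper flavan (2R,3S,4R) (2-aryl α, 3-OH β, 4-aryl β; 2,3-trans-3,4-cis) and the lower unit (2R,3R) with the galloyl ester on O3; (+)-dihydrorobinetin, (−)-epigallocatechin and 3,4,5-tris(benzyloxy)benzoic acid are taken as purchasable.

## Retrosynthetic overview

1. Last operation: hydrogenolysis of twelve benzyl ethers. Before it, the two flavan halves are joined between C4 of ring C (upper unit) and C8 of ring D (lower unit).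
2. Key union: the 3β,4β-oxirane of the benzylated upper flavan reacts with the C8-difluoroborane of benzylated epigallocatechin gallate. Boron docks on the oxirane oxygen, C4–O ionises, and C8 passes from boron to C4 on the face of O3.
3. Enabling feature: O3 on C3 of ring C is cis to the C4–C8 bond, and C4 is benzylic and para to O7 of ring A. C8 of ring D lies between O1 and O7 and para to O5, so it migrates readily from boron.
4. Upper half from (+)-dihydrorobinetin (rings A, C, B; C2 and C3 bought): benzylation, C4=O reduction, Mitsunobu closure. Lower half from (−)-epigallocatechin (rings D, F, E; C2 and C3 bought): benzylation, esterification of O3 with 3,4,5-tris(benzyloxy)benzoic acid (galloyl ring), C8 bromination, borylation.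
5. Ring order: all six-membered rings are bought. The only ring made is the temporary oxirane (step 3), which is opened again in step 8.

Key step: step 8

## Route

Step 1
Reactants: 1 (+)-dihydrorobinetin; 2 benzyl bromide
Product: 3 (2R,3R)-7-benzyloxy-3-hydroxy-2-(3,4,5-tribenzyloxyphenyl)chroman-4-one
Conditions: BnBr (4.4 equiv), K2CO3, DMF, rt, argon, degassed
Reagents that add atoms: benzyl bromide, BrCc1ccccc1
Why: Williamson etherification of the four phenols; the aliphatic 3-OH is not alkylated by carbonate, and the mild, air-free conditions should keep the 2,3-trans ketol from ring-opening or oxidising.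

Step 2
Reactants: 3 tetra-O-benzyl-dihydrorobinetin
Product: 4 (2R,3S,4R)-7-benzyloxy-2-(3,4,5-tribenzyloxyphenyl)chroman-3,4-diol (2,3-trans-3,4-trans; 3β-OH, 4α-OH)
Conditions: NaBH4, THF/MeOH, 0 °C; water quench; crystallisation
Reagents that add atoms: none
Why: Borohydride reduction of the aryl ketone; hydride should add axially to C4 of the 2,3-trans-dihydroflavonol to give mainly the diequatorial 3,4-trans diol (4R), and the minor 3,4-cis epimer is removed by crystallisation.

Step 3
Reactants: 4 trans,trans-diol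
Product: 5 (2R,3S,4S)-7-benzyloxy-3,4-epoxy-2-(3,4,5-tribenzyloxyphenyl)chroman (3β,4β-oxirane, trans to the 2-aryl group)
Conditions: PPh3, DIAD, THF, 0 °C → rt; rapid filtration through Et3N-deactivated basic alumina; used at once
Reagents that add atoms: none
Why: Mitsunobu cyclodehydration of a trans-1,2-diol: within the dioxyphosphorane the para-alkoxybenzylic C4–O bond is the one that should break, so the 3β-oxygen closes onto C4 with inversion (3-exo-tet), C3 keeps its configuration and the β-oxirane results.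

Step 4
Reactants: 6 (−)-epigallocatechin; 2 benzyl bromide
Product: 7 (2R,3R)-5,7-bis(benzyloxy)-2-(3,4,5-tribenzyloxyphenyl)chroman-3-ol (penta-O-benzyl-epigallocatechin)
Conditions: BnBr (5.5 equiv), K2CO3, DMF, 0 °C → rt, argon, degassed
Reagents that add atoms: benzyl bromide, BrCc1ccccc1
Why: Williamson etherification of the five phenols; the secondary 3-OH is not alkylated by carbonate, and low temperature with exclusion of air should avoid C2 epimerisation and oxidation of the pyrogallol ring.

Step 5
Reactants: 7 penta-O-benzyl-epigallocatechin; 8 3,4,5-tris(benzyloxy)benzoic acid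
Product: 9 (2R,3R)-5,7-bis(benzyloxy)-2-(3,4,5-tribenzyloxyphenyl)chroman-3-yl 3,4,5-tribenzyloxybenzoate (octa-O-benzyl-EGCG)
Conditions: 8 (1.5 equiv), DCC (1.6 equiv), DMAP (0.2 equiv), CH2Cl2, 0 °C → rt
Reagents that add atoms: 3,4,5-tris(benzyloxy)benzoic acid, OC(=O)c1cc(OCc2ccccc2)c(OCc2ccccc2)c(OCc2ccccc2)c1
Why: Steglich esterification of the axial 3-OH through the N-acylpyridinium ion; only the O–H bond reacts, so C2 and C3 keep their configuration.

Step 6
Reactants: 9 octa-O-benzyl-EGCG; 10 N-bromosuccinimide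
Product: 11 8-bromo-octa-O-benzyl-EGCG
Conditions: NBS (1.05 equiv), CH2Cl2, −78 → 0 °C, dark
Reagents that add atoms: N-bromosuccinimide, O=C1CCC(=O)N1Br
Why: Electrophilic aromatic bromination; ring D with three oxygen donors is far more reactive than ring E or the ester-deactivated galloyl ring, and in 5,7-di-O-benzyl flavans C8 (between O1 and O7) is attacked in preference to C6.

Step 7
Reactants: 11 8-bromo-octa-O-benzyl-EGCG; 12 pinacolborane; 13 potassium hydrogen difluoride
Product: 15 potassium (octa-O-benzyl-EGCG-8-yl)trifluoroborate, via pinacol boronate 14 (not isolated)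
Conditions: PdCl2(MeCN)2 (3 mol%), 2-dicyclohexylphosphino-2',6'-dimethoxybiphenyl (12 mol%), pinacolborane, Et3N, 1,4-dioxane, 80 °C; then aq. KHF2, THF/MeOH, rt
Reagents that add atoms: pinacolborane, CC1(C)OBOC1(C)C; potassium hydrogen difluoride, [K+].[F-].F
Why: Miyaura-type borylation in which zerovalent palladium inserts into the C8–Br bond (the bulky biaryl phosphine permits the di-ortho-substituted, electron-rich case), followed by pinacol-to-fluoride exchange with KHF2; ester, benzyl ethers and stereocentres are not affected.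

Step 8
Reactants: 15 potassium aryltrifluoroborate; 5 3β,4β-oxirane
Product: 18 dodeca-O-benzyl robinetinidol-(4β→8)-epigallocatechin 3-O-gallate, via aryldifluoroborane 16 (not isolated), via 3-O-difluoroboryl adduct 17 (not isolated)
Conditions: 15 (1.1 equiv), TMSCl (1.1 equiv), CH2Cl2, 0 °C, 30 min; cool to −78 °C; 2,6-di-tert-butyl-4-methylpyridine (0.2 equiv); slow addition of 5 (1.0 equiv) in CH2Cl2, −78 → −30 °C; aq. NaHCO3
Reagents that add atoms: none
Why: Proposed new method: TMSCl abstracts one fluoride from 15 to give the Lewis-acidic aryldifluoroborane 16, whose boron binds the oxirane oxygen of 5; the C4–O bond then ionises to the benzylic cation that O7 of ring A stabilises as a para-quinone-methide oxocarbenium ion, and the ring-D carbon C8 migrates from the now tetracoordinate boron, still held on O3, to C4 through a five-membered cyclic transition state (B–O3–C3–C4–C8), leaving the difluoroborinate 17 that aqueous work-up hydrolyses. The closest known reaction types are the Petasis borono-Mannich reaction (an aryl group handed from a boronate on a neighbouring oxygen to the adjacent cationic carbon) and the retentive, syn openings of aryl-substituted and glycal epoxides by nucleophiles carried on boron or aluminium bound to the oxirane oxygen. No ring is closed: the oxirane, the temporary ring, is opened, and the only cyclic array is the five-membered transition state. The new stereocentre C4 is set by the tether: the aryl group can reach C4 only from the face of the boron-bearing O3, which gives the 4β (4R), 3,4-cis product, while C2 and C3 are not touched. Three selectivities are needed: C8 over C6, secured by ipso substitution at the C8–B bond; 3,4-cis over the innate 3,4-trans preference of a 2,3-trans flavan-4-yl cation, secured by delivery from O3; and aryl transfer over the 1,2-hydride shift to the flavan-3-one, favoured by the high migratory aptitude of the 2,4,6-trioxygenated aryl group and by the absence of any stronger external Lewis acid at low temperature.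

Step 9
Reactants: 18 dodeca-O-benzyl dimer
Product: 19 robinetinidol-(4β→8)-epigallocatechin 3-O-gallate (target)
Conditions: H2 (1 atm), Pd(OH)2 on carbon, THF/MeOH/H2O, rt; filtration through Celite under argon; lyophilisation
Reagents that add atoms: none
Why: Catalytic hydrogenolysis of the twelve benzyl ethers under neutral conditions; the gallate ester, the C2–O1 bonds and the interflavan bond of a 5-deoxy upper unit should be left intact, as is usual for galloylated flavan-3-ol oligomers.

## Compound list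

1 | (+)-dihydrorobinetin, (2R,3R)-3,7-dihydroxy-2-(3,4,5-trihydroxyphenyl)chroman-4-one | O=C1c2ccc(O)cc2O[C@H](c2cc(O)c(O)c(O)c2)[C@H]1O | starting material
2 | benzyl bromide | BrCc1ccccc1 | starting material
3 | (2R,3R)-7-benzyloxy-3-hydroxy-2-(3,4,5-tribenzyloxyphenyl)chroman-4-one | O=C1c2ccc(OCc3ccccc3)cc2O[C@H](c2cc(OCc3ccccc3)c(OCc3ccccc3)c(OCc3ccccc3)c2)[C@H]1O | intermediate
4 | (2R,3S,4R)-7-benzyloxy-2-(3,4,5-tribenzyloxyphenyl)chroman-3,4-diol | O[C@@H]1c2ccc(OCc3ccccc3)cc2O[C@H](c2cc(OCc3ccccc3)c(OCc3ccccc3)c(OCc3ccccc3)c2)[C@H]1O | intermediate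
5 | (2R,3S,4S)-7-benzyloxy-3,4-epoxy-2-(3,4,5-tribenzyloxyphenyl)chroman | c1ccccc1COc1ccc2c(c1)O[C@H](c1cc(OCc3ccccc3)c(OCc3ccccc3)c(OCc3ccccc3)c1)[C@H]1O[C@H]12 | intermediate
6 | (−)-epigallocatechin, (2R,3R)-2-(3,4,5-trihydroxyphenyl)chroman-3,5,7-triol | O[C@@H]1Cc2c(O)cc(O)cc2O[C@@H]1c1cc(O)c(O)c(O)c1 | starting material
7 | penta-O-benzyl-epigallocatechin, (2R,3R)-5,7-bis(benzyloxy)-2-(3,4,5-tribenzyloxyphenyl)chroman-3-ol | O[C@@H]1Cc2c(OCc3ccccc3)cc(OCc3ccccc3)cc2O[C@@H]1c1cc(OCc2ccccc2)c(OCc2ccccc2)c(OCc2ccccc2)c1 | intermediate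
8 | 3,4,5-tris(benzyloxy)benzoic acid | OC(=O)c1cc(OCc2ccccc2)c(OCc2ccccc2)c(OCc2ccccc2)c1 | starting material
9 | octa-O-benzyl-EGCG, (2R,3R) | O=C(O[C@@H]1Cc2c(OCc3ccccc3)cc(OCc3ccccc3)cc2O[C@@H]1c1cc(OCc2ccccc2)c(OCc2ccccc2)c(OCc2ccccc2)c1)c1cc(OCc2ccccc2)c(OCc2ccccc2)c(OCc2ccccc2)c1 | intermediate
10 | N-bromosuccinimide | O=C1CCC(=O)N1Br | starting material
11 | 8-bromo-octa-O-benzyl-EGCG | O=C(O[C@@H]1Cc2c(OCc3ccccc3)cc(OCc3ccccc3)c(Br)c2O[C@@H]1c1cc(OCc2ccccc2)c(OCc2ccccc2)c(OCc2ccccc2)c1)c1cc(OCc2ccccc2)c(OCc2ccccc2)c(OCc2ccccc2)c1 | intermediate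
12 | pinacolborane | CC1(C)OBOC1(C)C | starting material
13 | potassium hydrogen difluoride | [K+].[F-].F | starting material
14 | 8-(pinacolatoboryl)-octa-O-benzyl-EGCG (not isolated) | O=C(O[C@@H]1Cc2c(OCc3ccccc3)cc(OCc3ccccc3)c(B3OC(C)(C)C(C)(C)O3)c2O[C@@H]1c1cc(OCc2ccccc2)c(OCc2ccccc2)c(OCc2ccccc2)c1)c1cc(OCc2ccccc2)c(OCc2ccccc2)c(OCc2ccccc2)c1 | intermediate
15 | potassium (octa-O-benzyl-EGCG-8-yl)trifluoroborate | O=C(O[C@@H]1Cc2c(OCc3ccccc3)cc(OCc3ccccc3)c([B-](F)(F)F)c2O[C@@H]1c1cc(OCc2ccccc2)c(OCc2ccccc2)c(OCc2ccccc2)c1)c1cc(OCc2ccccc2)c(OCc2ccccc2)c(OCc2ccccc2)c1.[K+] | intermediate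
16 | 8-(difluoroboryl)-octa-O-benzyl-EGCG (not isolated) | O=C(O[C@@H]1Cc2c(OCc3ccccc3)cc(OCc3ccccc3)c(B(F)F)c2O[C@@H]1c1cc(OCc2ccccc2)c(OCc2ccccc2)c(OCc2ccccc2)c1)c1cc(OCc2ccccc2)c(OCc2ccccc2)c(OCc2ccccc2)c1 | intermediate
17 | 3-O-difluoroboryl ether of the coupled dodeca-O-benzyl dimer, upper unit (2R,3S,4R) (not isolated) | O=C(O[C@@H]1Cc2c(OCc5ccccc5)cc(OCc5ccccc5)c([C@H]3c4ccc(OCc5ccccc5)cc4O[C@H](c4cc(OCc5ccccc5)c(OCc5ccccc5)c(OCc5ccccc5)c4)[C@H]3OB(F)F)c2O[C@@H]1c1cc(OCc5ccccc5)c(OCc5ccccc5)c(OCc5ccccc5)c1)c1cc(OCc5ccccc5)c(OCc5ccccc5)c(OCc5ccccc5)c1 | intermediate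
18 | dodeca-O-benzyl robinetinidol-(4β→8)-epigallocatechin 3-O-gallate, upper unit (2R,3S,4R), lower unit (2R,3R) | O=C(O[C@@H]1Cc2c(OCc5ccccc5)cc(OCc5ccccc5)c([C@H]3c4ccc(OCc5ccccc5)cc4O[C@H](c4cc(OCc5ccccc5)c(OCc5ccccc5)c(OCc5ccccc5)c4)[C@H]3O)c2O[C@@H]1c1cc(OCc5ccccc5)c(OCc5ccccc5)c(OCc5ccccc5)c1)c1cc(OCc5ccccc5)c(OCc5ccccc5)c(OCc5ccccc5)c1 | intermediate
19 | robinetinidol-(4β→8)-epigallocatechin 3-O-gallate | O=C(O[C@@H]1Cc2c(O)cc(O)c([C@H]3c4ccc(O)cc4O[C@H](c4cc(O)c(O)c(O)c4)[C@H]3O)c2O[C@@H]1c1cc(O)c(O)c(O)c1)c1cc(O)c(O)c(O)c1 | target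

## Step count and risks

Total step count: 9. Longest linear sequence: 6 steps (steps 4, 5, 6, 7, 8, 9).

Steps most likely to fail:

**Step 8 (proposed new method).** The benzylic cation may undergo a 1,2-hydride shift from C3 to give the flavan-3-one before the aryl group is transferred. Alternatively, protodeboronation of 16 may release free arene, which would then capture the cation without the tether and lose facial control. The fallback uses known chemistry, sets out from diol 4 and arene 9, and returns at 18. It is the Lewis-acid Friedel–Crafts union established for benzylated flavan-3,4-diols with benzylated flavan-3-ols: 4 and an excess of 9 (4 equiv) with TMSOTf (0.5 equiv) in CH2Cl2 at −78 → −40 °C. The 4-OH should ionise and the flavan-4-yl cation should be trapped at C8 of ring D. Without the boron tether both C4 epimers are expected: the wanted 4β compound 18 and the 4α (3,4-trans) epimer of 18 F1, which is likely to predominate. They would be separated by preparative HPLC, excess 9 recovered, and 18 taken into step 9 unchanged.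

**Step 3.** The activated benzylic C4–O bond may ionise before ring closure, leading to elimination or rearrangement. Loss of regiocontrol in the activation (departure of O3 instead of O4) would lead to the diastereomeric α-oxirane, and the acid-labile oxirane may decompose during isolation. The fallback sets out from 4 and returns at 5 by a halohydrin route, in which the leaving group can only sit on C4. HCl (2 M in Et2O) in CH2Cl2 over 4 Å sieves at 0 °C should replace the para-alkoxybenzylic 4-OH by chloride to give (2R,3R)-7-benzyloxy-4-chloro-2-(3,4,5-tribenzyloxyphenyl)chroman-3-ol F2 as a C4-epimer mixture. NaH in THF at −20 °C then closes the oxirane from the 3β-alkoxide. Both epimers should converge on 5, because the benzylic chloride epimerises through its ion pair and a 3β-oxygen can only close the β-oxirane.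

**Step 7.** Oxidative addition into the di-ortho-substituted, electron-rich C8–Br bond may be slow, with hydrodebromination competing, and protodeboronation may occur during the fluoride exchange. The fallback sets out from 9 and returns at 15, replacing palladium catalysis by halogen–magnesium exchange. N-Iodosuccinimide in CH2Cl2/DMF at 0 °C should give 8-iodo-octa-O-benzyl-EGCG F3. iPrMgCl·LiCl in THF at −40 °C (the two ortho oxygens accelerate the exchange, and the ester should survive at this temperature) gives the 8-(chloromagnesio) derivative F4 (not isolated). B(OMe)3 traps it as the dimethyl 8-boronate F5 (not isolated), and aqueous KHF2 converts this to 15.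

## Further compounds

F1 | step 8 | 4α-epimer of 18 (upper unit 2R,3S,4S; 3,4-trans) | O=C(O[C@@H]1Cc2c(OCc5ccccc5)cc(OCc5ccccc5)c([C@@H]3c4ccc(OCc5ccccc5)cc4O[C@H](c4cc(OCc5ccccc5)c(OCc5ccccc5)c(OCc5ccccc5)c4)[C@H]3O)c2O[C@@H]1c1cc(OCc5ccccc5)c(OCc5ccccc5)c(OCc5ccccc5)c1)c1cc(OCc5ccccc5)c(OCc5ccccc5)c(OCc5ccccc5)c1
F2 | step 3 | (2R,3R)-7-benzyloxy-4-chloro-2-(3,4,5-tribenzyloxyphenyl)chroman-3-ol, C4-epimer mixture | ClC1c2ccc(OCc3ccccc3)cc2O[C@H](c2cc(OCc3ccccc3)c(OCc3ccccc3)c(OCc3ccccc3)c2)[C@H]1O
F3 | step 7 | 8-iodo-octa-O-benzyl-EGCG | O=C(O[C@@H]1Cc2c(OCc3ccccc3)cc(OCc3ccccc3)c(I)c2O[C@@H]1c1cc(OCc2ccccc2)c(OCc2ccccc2)c(OCc2ccccc2)c1)c1cc(OCc2ccccc2)c(OCc2ccccc2)c(OCc2ccccc2)c1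
F4 | step 7 | 8-(chloromagnesio)-octa-O-benzyl-EGCG | O=C(O[C@@H]1Cc2c(OCc3ccccc3)cc(OCc3ccccc3)c([Mg]Cl)c2O[C@@H]1c1cc(OCc2ccccc2)c(OCc2ccccc2)c(OCc2ccccc2)c1)c1cc(OCc2ccccc2)c(OCc2ccccc2)c(OCc2ccccc2)c1
F5 | step 7 | dimethyl (octa-O-benzyl-EGCG-8-yl)boronate | O=C(O[C@@H]1Cc2c(OCc3ccccc3)cc(OCc3ccccc3)c(B(OC)OC)c2O[C@@H]1c1cc(OCc2ccccc2)c(OCc2ccccc2)c(OCc2ccccc2)c1)c1cc(OCc2ccccc2)c(OCc2ccccc2)c(OCc2ccccc2)c1
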